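At 60.0 s the midnight flask has made 26.7% of product against 16.3% in the dawn flask, and the midnight flask was charged with twice the substrate and, at equal loading, twice the catalyst.

common to all: free catalyst 0.057 mol%
- midnight: substrate 20 mM; the very flask that is asked about, followed so far
- dawn: substrate 10 mM; run made earlier
- flask: substrate 20 mM

| run | time / s | product / % | substrate / % |
|---|---|---|---|
| midnight | 12.0 | 5.7 | 94.4 |
| midnight | 25.0 | 11.9 | 87.9 |
| midnight | 40.0 | 18.8 | 81.8 |
| midnight | 50.0 | 22.9 | 77.1 |
| midnight | 60.0 | 26.7 | 73.4 |
| midnight | 80.0 | 34.1 | 65.9 |
| dawn | 10.0 | 3.0 | 96.8 |
| dawn | 12.0 | 3.5 | 96.6 |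
| dawn | 20.0 | 6.0 | 93.7 |
| dawn | 40.0 | 11.5 | 88.7 |
| dawn | 60.0 | 16.3 | 83.2 |

(readings scatter by 0.3 percentage points)



- apparent order in free catalyst when 5.0% of the substrate are converted (percent change of the rate of making product for one percent more free catalyst charged)

A bench rule reads such a pair. If the substrate decays pseudo-first-order, the clock L = −ln(1 − x), with x the fraction converted, grows steadily with time, and at equal loading its pace follows the catalyst concentration. The doubling order n, the power of two by which L grows when the charge is doubled at equal loading, is then 0.804 from the pair at 60.0 s.

The rule has a border in the scatter. At 12.0 s, when the midnight flask stands near the asked conversion, the dawn flask reads 3.5%, and the scatter is 8.57% of that reading, which moves n by 0.124. At 60.0 s the scatter is 1.84% of the dawn reading and moves n by 0.0266, so the later pair is the one to use. This reckoning commits to n as the order, although n is a mean between the two charges.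

The forecast gives 0.75, lower than this reckoning, and sees in the order “partial resting in an inactive dimer or aggregate”.

The flask gives 0.79, so the forecast holds within its margin.

    substrate + free catalyst ⇌ catalyst intermediate (K = 32.0 M⁻¹, k = 1100 M⁻¹ s⁻¹)
    catalyst intermediate → free catalyst + product (k = 71.0 s⁻¹)
    2 free catalyst ⇌ resting dimer, settled at all times (K = 32000 M⁻¹)

After 0.250 min the flask holds 27.2% of its catalyst as resting dimer, parked off-cycle. The simulated run without that parking has an order of 1.0. By the bench rule, an order of that size multiplies L by 2.00 per doubling, against 1.75 read from the midnight and dawn pair.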